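## Structural features

The target, (2R,3R,6R,8S)-2,8-dibromo-3,7,7-trimethyl-11-methylidenespiro[5.5]undecan-3-ol, is a β-chamigrene-type spiro[5.5]undecane whose two six-membered carbocycles meet only at the quaternary carbon C6. Ring A (C6–C11) holds the gem-dimethyl carbon C7, a secondary bromide at C8 and an exocyclic methylidene on C11. Ring B (C1–C6) holds a trans bromohydrin: bromine on C2 and a tertiary methyl carbinol at C3. C11, C6 and C7 are three contiguous fully substituted carbons, C8 sits directly beside C7 (a neopentyl position), and C2/C3 are adjacent stereocentres lying 1,3 and 1,4 to C6. On ring B the C3 hydroxyl is on the face occupied by C11 and the C2 bromine on the face occupied by C7; on ring A the C8 bromine is cis to C1. The fragile groups are the two secondary bromides (elimination; the C2 bromide closes to an epoxide with the neighbouring alkoxide), the tertiary alcohol (ionisation, dehydration) and the 1,1-disubstituted alkene (migration into ring A with acid or metal hydrides). The real difficulty is the congested C6/C7 pair next to a C8 bromide that cannot be installed by substitution at a neopentyl carbon, together with the relay of configuration from C8 across C7 to C6 and on to C2/C3. The key step exploits the fact that C11 (ring A) and C3 (ring B) can both be carbonyl carbons and are 1,5-related through C6: an enol–alkene photocycloaddition followed by retro-aldol opening gives exactly such a 1,5-diketone on a quaternary carbon, making C6–C11, C4–C5 and ring A in one operation.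

## Logic of the disconnections

**20 ⇒ 19.** The C2–Br and C3–O bonds are cut. A trans bromohydrin with oxygen on the more substituted carbon is the retron of anti addition of bromine and water to a C2=C3 alkene. This removes two stereocentres and both heteroatoms of ring B, leaving only C6 and C8 as stereocentres in 19. The forward step must prefer the trisubstituted ring alkene over the C11 methylidene and must place bromine on the ring B face anti to C11.

**19 ⇒ 18.** The C2=C3 double bond is cut (ring-closing metathesis retron). Ring B opens to an allyl and a 3-methylbut-3-enyl chain on C6. The forward step needs a catalyst that closes the six-membered ring and leaves the C11 methylidene alone.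

**18 ⇒ 17.** Both C=CH2 bonds (at C11 and at C3) are cut back to carbonyls. This exposes the 1,5-diketone. The forward step must be non-basic, because a 1,5-diketone cyclises by aldol reaction, and must reach the neopentyl C11 carbonyl.

**17 ⇒ 15 (through 16).** The C6–C11 and C4–C5 bonds are cut. This removes ring A and the quaternary stereocentre and leaves an open chain with a single stereocentre. The forward step must close in the straight 1,6 sense, must take its facial bias from the C–Br stereocentre, and must tolerate an alkyl bromide and two isolated alkenes under irradiation.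

**15 ⇒ 13 + 14 (14 from 12; 13 from 11).** The C5–C6 bond of the dodecane chain of 15 is cut, so that all five diketone carbons come from 12 through its terminal carbanion. The forward step is a substitution at a β-branched primary carbon next to a C–Br bond and must avoid elimination.

**11 ⇒ 10 ⇒ 8 (through 9).** The C–Br bond is cut. Bromine is introduced as an electrophile onto an auxiliary-bound enolate, so no displacement at the neopentyl carbon is ever needed and the only stereocentre of the acyclic series is set by the auxiliary. The forward steps need the (4R) auxiliary for the (2R) bromide and a reductive auxiliary removal that does not close the bromohydrin to an epoxide.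

**8 ⇒ 7 ⇒ 4 + 5 (through 6).** The C=CH2 bond and the allyl–carbonyl bond are cut, tracing the 1,4-diene to a hindered carboxylic acid and an allyl donor. The forward steps need an acylation that does not conjugate the allyl ketone and a base-free methylenation of a hindered, easily enolised ketone.

**4 ⇒ 1 + 2 (through 3).** The N–acyl bond is cut. Compound 2 supplies the gem-dimethyl carbon, the two-carbon acyl arm and the hindered carboxyl in one piece, and the auxiliary is loaded in the same step. The forward step must open 2 at the carbonyl remote from the gem-dimethyl group.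

## Other disconnections considered

**Alternative 1:** The cut is C1–C6, with a temporary C1–C11 bond. A copper or rhodium carbenoid (Cu(acac)2 or Rh2(OAc)4) from the diazoketone A2 would add across the tetrasubstituted C6=C11 alkene of a preformed ring A to give the tricyclic cyclopropyl ketone A1. A homo-1,5-hydrogen shift from the C11 methyl (retro-ene) would then open the cyclopropane to the C11 methylidene and a C2 ketone.
- In its favour: the quaternary C6 is made by a carbene addition that, like the photocycloaddition of the chosen plan, is little affected by congestion; on this point the two are equal.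
- It is better than the chosen plan in two respects: the methylidene appears without any carbonyl olefination at the neopentyl C11, and C8 travels as a robust silyl ether instead of a secondary bromide.
- Against it: the face of the ring A alkene is controlled only by the C8 silyloxy group across C7, a weaker relay than the chair-like biradical of the chosen plan.
- Ring B emerges with only a C2 ketone, so the C3 methyl carbinol and the C2 bromide need α-methylation, α-hydroxylation, reduction and substitution, with two stereocentres set by reagent approach.
- The C8 oxygen must finally be replaced by bromine with inversion at a neopentyl secondary carbon, the one transformation the chosen plan is built to avoid.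
- Closure of a six-membered ring by a carbenoid also competes with C–H insertion.
- Step economy after the key step is clearly worse than the three steps of the chosen plan.

**Alternative 2:** The cut is C3–O and C2–Br, with a carboxyl on C6 (the future C11) as the internal nucleophile. N-Bromosuccinimide would convert the cyclohexenecarboxylic acid A4 into the bridged bromo δ-lactone A3.
- It is better than the chosen plan on stereocontrol at C2/C3: the tether forces the C3 oxygen onto the C11 face and bromine onto the opposite face, whereas step 10 of the chosen plan relies on an untethered facial preference.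
- Regiochemistry is the same in both (attack at the tertiary C3), so they are equal there.
- Against it: ring A is still open in A3 and must be closed by attack of a C10 carbon nucleophile on the lactone carbonyl flanked by C6 and C7. That is polar bond formation in the most congested region, in the presence of a secondary bromide.
- The quaternary C6 stereocentre must be set relative to C8 in a separate earlier operation, whereas the chosen plan creates it in the key step.
- The free C8 hydroxyl of A4 could compete as a nucleophile for the bromonium ion and must later be exchanged for bromine with inversion at the neopentyl carbon.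
- Overall the alternative is stronger on ring B and weaker on ring A, and longer.

**Alternative 3:** The cuts are C5–C6 and C1–C6. The kinetic α'-enolate of the ring A enone A6 would be alkylated twice by the bis-iodide A7 (first intermolecularly, then, after a second deprotonation, intramolecularly) to give the spiro enone A5.
- It is better than the chosen plan in convergence: ring A and the C1–C5 chain are made separately.
- It is also better in absolute control at C2/C3, which would come from a ligand-controlled OsO4 dihydroxylation of an acyclic alkene rather than from substrate bias.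
- The acetonide and silyl ether are sturdier than a bromohydrin; the two plans are equal in needing an inverting cyclic-sulfate or related step only if a cis-diol is chosen.
- Against it: both new bonds are SN2 alkylations at C6 beside the gem-dimethyl carbon. The second creates a quaternary centre next to a quaternary centre using a β-oxygenated primary iodide, which is a slow electrophile prone to elimination.
- The order in which the two iodides react and the face of the ring closure decide the C6 configuration and are not obviously controlled.
- The enone must afterwards be reduced and methylenated, C2 inverted to the bromide, and C8 converted with inversion at the neopentyl position.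
- Mechanistically this alternative asks most of polar chemistry exactly where the target is most hindered; the chosen plan asks for light instead.

Key step: step 7

## Remarks and assumptions before the steps

- Assumption: the boron-enolate bromination follows the facial sense of the chelated-enolate alkylations of this auxiliary class, so the (4R)-benzyl auxiliary is the one that gives the (2R) bromide 10.
- Structure check: 15 is (7S) and 17 is (2S,4S). These correlate with (6R,8S) in 19 and 20, and with (3R) at the quaternary carbon of 18. The letter changes at the quaternary carbon because the CIP ranking changes when C=O becomes C=CH2; the centre is not touched.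
- Design choices: the auxiliary opens the anhydride directly; both carbonyls of 17 are methylenated in one operation; the bromohydrin is made in one step, because a cis-dihydroxylation / cyclic sulfate detour would need more steps.
- Locants C1–C11 are those of the spiro[5.5]undecane target.

## Route

**Step 1**
Reactants: 1 (4R)-4-benzyl-1,3-oxazolidin-2-one; 2 3,3-dimethyloxolane-2,5-dione (2,2-dimethylsuccinic anhydride)
Product: 4 4-[(4R)-4-benzyl-2-oxo-1,3-oxazolidin-3-yl]-2,2-dimethyl-4-oxobutanoic acid, via N-lithio oxazolidinone 3 (not isolated)
Conditions: n-BuLi, THF, −78 °C; then 2, −78 → 0 °C; 1 M HCl work-up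
Reagents that add atoms: none
Why: N-Acylation of a lithiated oxazolidinone by a cyclic anhydride with ring opening; the nucleophile should take the carbonyl next to CH2, away from the gem-dimethyl carbon, which leaves the hindered carboxylic acid free for the next step.

**Step 2**
Reactants: 4 4-[(4R)-4-benzyl-2-oxo-1,3-oxazolidin-3-yl]-2,2-dimethyl-4-oxobutanoic acid; 5 allyltributylstannane
Product: 7 (4R)-4-benzyl-3-(3,3-dimethyl-4-oxohept-6-enoyl)-1,3-oxazolidin-2-one, via acid chloride 6 (not isolated)
Conditions: (COCl)2, DMF (cat.), CH2Cl2, 0 → 23 °C; concentrate; 5, Pd(PPh3)4 (5 mol%), THF, 60 °C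
Reagents that add atoms: none
Why: Acid chloride formation followed by Stille acylation: oxidative addition of the acyl chloride to zerovalent palladium, allyl transfer from tin and reductive elimination should give the β,γ-unsaturated ketone. The neutral medium and the fully substituted α-carbon limit conjugation of the allyl ketone.

**Step 3**
Reactants: 7 (4R)-4-benzyl-3-(3,3-dimethyl-4-oxohept-6-enoyl)-1,3-oxazolidin-2-one
Product: 8 (4R)-4-benzyl-3-(3,3-dimethyl-4-methylidenehept-6-enoyl)-1,3-oxazolidin-2-one
Conditions: Zn, CH2Br2, TiCl4 (reagent pre-formed in THF, 5 °C); 7, CH2Cl2, 0 → 23 °C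
Reagents that add atoms: dibromomethane, BrCBr
Why: Takai–Lombardo methylenation; the zinc/titanium methylene reagent is non-basic, so the doubly activated allyl ketone should be neither enolised nor isomerised, and imide and carbamate carbonyls are not attacked at this temperature.

**Step 4**
Reactants: 8 (4R)-4-benzyl-3-(3,3-dimethyl-4-methylidenehept-6-enoyl)-1,3-oxazolidin-2-one
Product: 10 (4R)-4-benzyl-3-[(2R)-2-bromo-3,3-dimethyl-4-methylidenehept-6-enoyl]-1,3-oxazolidin-2-one, via Z-dibutylboron enolate 9 (not isolated)
Conditions: n-Bu2BOTf, i-Pr2NEt, CH2Cl2, −78 → 0 °C; NBS, −78 °C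
Reagents that add atoms: N-bromosuccinimide, O=C1CCC(=O)N1Br
Why: Evans auxiliary-controlled α-bromination: the chelated Z boron enolate should be brominated on the face away from the benzyl group, giving the (2R) bromide from the (4R) auxiliary, and the minor diastereomer is removable by chromatography. The C–Br bond is made by electrophilic bromination, so no substitution at the neopentyl carbon is required.

**Step 5**
Reactants: 10 (4R)-4-benzyl-3-[(2R)-2-bromo-3,3-dimethyl-4-methylidenehept-6-enoyl]-1,3-oxazolidin-2-one
Product: 11 (2R)-2-bromo-3,3-dimethyl-4-methylidenehept-6-en-1-ol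
Conditions: LiBH4, Et2O, H2O (1 equiv), 0 °C; pH 7 work-up
Reagents that add atoms: none
Why: Reductive cleavage of the N-acyl oxazolidinone: hydride should attack the exocyclic carbonyl, which the α-bromine activates, and release the primary alcohol and the auxiliary. Low temperature and a neutral work-up keep the neopentyl bromohydrin from closing to the epoxide.

**Step 6**
Reactants: 11 (2R)-2-bromo-3,3-dimethyl-4-methylidenehept-6-en-1-ol; 12 pentane-2,4-dione (acetylacetone)
Product: 15 (7S)-7-bromo-8,8-dimethyl-9-methylidenedodec-11-ene-2,4-dione, via primary triflate 13 (not isolated), via acetylacetone dilithium dianion 14 (not isolated)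
Conditions: Tf2O, 2,6-lutidine, CH2Cl2, −78 °C; cold pentane filtration; then 14 [12, LiN(i-Pr)2 (2.1 equiv), THF, 0 °C], THF, −78 → −30 °C; aq. NH4Cl
Reagents that add atoms: none
Why: O-Triflation followed by alkylation of a β-diketone dianion at its terminal carbon; the primary triflate should react at low temperature while the neopentyl secondary bromide is inert to SN2. The product stays protected as its diketonate monoanion until the quench.

**Step 7**
Reactants: 15 (7S)-7-bromo-8,8-dimethyl-9-methylidenedodec-11-ene-2,4-dione
Product: 17 (2S,4S)-4-bromo-3,3-dimethyl-2-(3-oxobutyl)-2-(prop-2-enyl)cyclohexan-1-one, via cyclobutanol photoadduct 16 (not isolated)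
Conditions: hν (350 nm lamps, Pyrex), degassed cyclohexane, 0.005 M, 20 °C; silica gel on work-up
Reagents that add atoms: none
Why: The hydrogen-bonded enol of 15 (enolised toward the tether) is excited and its C=C should add to the 1,1-disubstituted alkene through a triplet 1,4-biradical, the oxygen-bearing enol carbon bonding to the fully substituted alkene carbon (C6–C11) and the other enol carbon to the alkene CH2 (C4–C5), to give cyclobutanol 16. Compound 16 is a strained β-hydroxy ketone and should open by retro-aldol to the 1,5-diketone 17; the closest known reaction type is the intramolecular de Mayo reaction. Ring A closes in the straight 1,6 mode (six-membered) set by the four-atom tether, since crossed addition would need a seven-membered ring. The only new stereocentre, the quaternary C6, is controlled by the C–Br stereocentre through a chair-like biradical with bromine equatorial, in which the larger allyl group sits equatorial on the alkene carbon and the alkene CH2 sits axial, where it can reach the enol carbon to form a cis-fused cyclobutane; this places allyl cis to bromine. The step needs reaction at the 1,1-disubstituted alkene and not at the terminal one, which the tether secures because the terminal alkene would require an eight-membered ring. It also needs a chromophore that is the only absorber: the alkyl bromide and the isolated alkenes are transparent above 300 nm. High dilution suppresses intermolecular addition, and a radical bond formation is little slowed by the two flanking quaternary carbons.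

**Step 8**
Reactants: 17 (2S,4S)-4-bromo-3,3-dimethyl-2-(3-oxobutyl)-2-(prop-2-enyl)cyclohexan-1-one
Product: 18 (1S,3R)-1-bromo-2,2-dimethyl-3-(3-methylbut-3-enyl)-4-methylidene-3-(prop-2-enyl)cyclohexane
Conditions: Cp2TiMe2 (4 equiv), toluene–THF, 70 °C, dark
Reagents that add atoms: dimethyltitanocene, C[Ti](C)(C1C=CC=C1)C1C=CC=C1
Why: Petasis methylenation: Cp2Ti=CH2 formed on heating should convert both carbonyls through oxatitanacyclobutanes. The reagent is non-basic, so the 1,5-diketone should not cyclise by aldol reaction, and it is small enough to reach the neopentyl C11 carbonyl.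

**Step 9**
Reactants: 18 (1S,3R)-1-bromo-2,2-dimethyl-3-(3-methylbut-3-enyl)-4-methylidene-3-(prop-2-enyl)cyclohexane
Product: 19 (6R,8S)-8-bromo-3,7,7-trimethyl-11-methylidenespiro[5.5]undec-2-ene
Conditions: second-generation Grubbs catalyst RuCl2(=CHPh)(H2IMes)(PCy3) (5 mol%), CH2Cl2, 40 °C
Reagents that add atoms: none
Why: Ring-closing metathesis: the ruthenium alkylidene should load on the monosubstituted allyl alkene and close onto the isopropenyl group to give the six-membered ring with a trisubstituted alkene, helped by the quaternary carbon. Closure onto the C11 methylidene would give a cyclobutene and should not compete.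

**Step 10**
Reactants: 19 (6R,8S)-8-bromo-3,7,7-trimethyl-11-methylidenespiro[5.5]undec-2-ene
Product: 20 (2R,3R,6R,8S)-2,8-dibromo-3,7,7-trimethyl-11-methylidenespiro[5.5]undecan-3-ol
Conditions: NBS (1.05 equiv), THF–H2O (3:1), 0 °C, dark
Reagents that add atoms: N-bromosuccinimide, O=C1CCC(=O)N1Br; water, O
Why: Bromohydrin formation: the trisubstituted ring B alkene is more nucleophilic than the hindered 1,1-disubstituted alkene, and the bromonium ion should form on the ring B face anti to the pseudo-axial C11, whose methylidene overhangs C1/C2. Water should then open it at the tertiary C3 from the opposite face (Markovnikov, anti addition), which sets C2–Br trans to C3–OH with the hydroxyl on the C11 face, as in (2R,3R).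

## Compound list

1 | (4R)-4-benzyl-1,3-oxazolidin-2-one | O=C1N[C@H](Cc2ccccc2)CO1 | starting material
2 | 3,3-dimethyloxolane-2,5-dione (2,2-dimethylsuccinic anhydride) | CC1(C)CC(=O)OC1=O | starting material
3 | lithium (4R)-4-benzyl-2-oxo-1,3-oxazolidin-3-ide | [Li]N1[C@H](Cc2ccccc2)COC1=O | intermediate (not isolated)
4 | 4-[(4R)-4-benzyl-2-oxo-1,3-oxazolidin-3-yl]-2,2-dimethyl-4-oxobutanoic acid | OC(=O)C(C)(C)CC(=O)N1[C@H](Cc2ccccc2)COC1=O | intermediate
5 | allyltributylstannane | C=CC[Sn](CCCC)(CCCC)CCCC | starting material
6 | 4-[(4R)-4-benzyl-2-oxo-1,3-oxazolidin-3-yl]-2,2-dimethyl-4-oxobutanoyl chloride | ClC(=O)C(C)(C)CC(=O)N1[C@H](Cc2ccccc2)COC1=O | intermediate (not isolated)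
7 | (4R)-4-benzyl-3-(3,3-dimethyl-4-oxohept-6-enoyl)-1,3-oxazolidin-2-one | C=CCC(=O)C(C)(C)CC(=O)N1[C@H](Cc2ccccc2)COC1=O | intermediate
8 | (4R)-4-benzyl-3-(3,3-dimethyl-4-methylidenehept-6-enoyl)-1,3-oxazolidin-2-one | C=CCC(=C)C(C)(C)CC(=O)N1[C@H](Cc2ccccc2)COC1=O | intermediate
9 | (Z)-dibutylboron enolate of 8 | C=CCC(=C)C(C)(C)/C=C(\OB(CCCC)CCCC)N1[C@H](Cc2ccccc2)COC1=O | intermediate (not isolated)
10 | (4R)-4-benzyl-3-[(2R)-2-bromo-3,3-dimethyl-4-methylidenehept-6-enoyl]-1,3-oxazolidin-2-one | C=CCC(=C)C(C)(C)[C@@H](Br)C(=O)N1[C@H](Cc2ccccc2)COC1=O | intermediate
11 | (2R)-2-bromo-3,3-dimethyl-4-methylidenehept-6-en-1-ol | OC[C@H](Br)C(C)(C)C(=C)CC=C | intermediate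
12 | pentane-2,4-dione (acetylacetone) | CC(=O)CC(C)=O | starting material
13 | (2R)-2-bromo-3,3-dimethyl-4-methylidenehept-6-en-1-yl trifluoromethanesulfonate | O=S(=O)(OC[C@H](Br)C(C)(C)C(=C)CC=C)C(F)(F)F | intermediate (not isolated)
14 | dilithium dianion of pentane-2,4-dione (C1,C3-dianion) | [Li+].[Li+].[CH2-]C(=O)[CH-]C(C)=O | intermediate (not isolated)
15 | (7S)-7-bromo-8,8-dimethyl-9-methylidenedodec-11-ene-2,4-dione | CC(=O)CC(=O)CC[C@H](Br)C(C)(C)C(=C)CC=C | intermediate (key-step precursor)
16 | 1-[(1R,3S,6S)-3-bromo-6-hydroxy-2,2-dimethyl-1-(prop-2-enyl)bicyclo[4.2.0]octan-7-yl]ethanone (cis-fused; bromine, allyl and hydroxyl on one face; the acetyl-bearing carbon is not defined and is lost in the retro-aldol) | O[C@]12CC[C@H](Br)C(C)(C)[C@@]1(CC=C)CC2C(C)=O | intermediate (not isolated)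
17 | (2S,4S)-4-bromo-3,3-dimethyl-2-(3-oxobutyl)-2-(prop-2-enyl)cyclohexan-1-one | O=C1CC[C@H](Br)C(C)(C)[C@@]1(CC=C)CCC(C)=O | intermediate (key-step product)
18 | (1S,3R)-1-bromo-2,2-dimethyl-3-(3-methylbut-3-enyl)-4-methylidene-3-(prop-2-enyl)cyclohexane | C=C1CC[C@H](Br)C(C)(C)[C@@]1(CC=C)CCC(C)=C | intermediate
19 | (6R,8S)-8-bromo-3,7,7-trimethyl-11-methylidenespiro[5.5]undec-2-ene | C=C1CC[C@H](Br)C(C)(C)[C@@]12CCC(C)=CC2 | intermediate
20 | (2R,3R,6R,8S)-2,8-dibromo-3,7,7-trimethyl-11-methylidenespiro[5.5]undecan-3-ol | C=C1CC[C@H](Br)C(C)(C)[C@@]12CC[C@@](C)(O)[C@H](Br)C2 | target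

## Step count and least certain steps

Total: 10 steps. Longest linear sequence: 10 steps (1 and 2 to 20). Steps 2 and 6 are two-operation steps counted once, because 6 and 13 are used without purification.

**Step 7 (key step).** Most likely to go wrong: bond formation on the other alkene face (allyl axial in the biradical), which would lead into the C6-epimeric series. Hydrogen abstraction from the doubly allylic CH2 by the excited enol, or inefficient reaction of the free enol, could also erode the step.
Fallback: set out from 13 and alkylate the lithium dienolate of 2,2,6-trimethyl-1,3-dioxin-4-one (LiN(i-Pr)2, THF–DMPU, −78 °C) at its methyl group to give 6-[(3S)-3-bromo-4,4-dimethyl-5-methylideneoct-7-enyl]-2,2-dimethyl-1,3-dioxin-4-one F1. This covalently locked enol is a more dependable chromophore, and its ring stiffens the enol partner in the chair-like closure. Irradiation (300 nm, MeCN–acetone) should give the cyclobutane-fused dioxanone photoadduct F2. Fragmentation with K2CO3 in MeOH should give methyl 3-[(1S,3S)-3-bromo-2,2-dimethyl-6-oxo-1-(prop-2-enyl)cyclohexyl]propanoate F3. Me(MeO)NH·HCl with i-PrMgCl should give 3-[(1S,3S)-3-bromo-2,2-dimethyl-6-oxo-1-(prop-2-enyl)cyclohexyl]-N-methoxy-N-methylpropanamide F4, and MeMgBr then returns to the route at 17. The neopentyl ring ketone is shielded and, if necessary, protected as its magnesium enolate by the excess base.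

**Step 10.** Most likely to go wrong: opening of the bromonium ion on the wrong face (the diaxial pathway from the C11 side), attack at C2 instead of C3, or competing reaction or transannular capture by the C11 methylidene.
Fallback: set out from 17 and methylenate only the unhindered methyl ketone (Zn, CH2Br2, TiCl4, 0 °C) to give (2S,4S)-4-bromo-3,3-dimethyl-2-(3-methylbut-3-enyl)-2-(prop-2-enyl)cyclohexan-1-one F5. Ring-closing metathesis should give (4S,6S)-4-bromo-5,5,9-trimethylspiro[5.5]undec-8-en-1-one F6. In F6 there is no second alkene, and the C11 carbonyl oxygen, fixed on the required face, can capture the bromonium ion at C3 through a six-membered oxocarbenium ion (halo-ketalisation-type participation). Hydrolysis of the bridged hemiketal should then give (4S,6S,8R,9R)-4,8-dibromo-9-hydroxy-5,5,9-trimethylspiro[5.5]undecan-1-one F7 on treatment with NBS in aqueous THF. Methylenation with excess Cp2TiMe2 (one equivalent is consumed by the tertiary alcohol) comes back to the route at 20.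

**Step 6.** Most likely to go wrong: elimination of triflic acid, or bromine-philic attack, by the strongly basic dianion on the vicinal bromo-triflate in place of substitution at the β-branched primary carbon.
Fallback: set out from 13 and use the lithiated N,N-dimethylhydrazone of acetone, an aza-enolate that alkylates hindered primary electrophiles cleanly, to give (5S)-5-bromo-6,6-dimethyl-7-methylidenedec-9-en-2-one N,N-dimethylhydrazone F8. Hydrolysis with aqueous oxalic acid should give (5S)-5-bromo-6,6-dimethyl-7-methylidenedec-9-en-2-one F9. Kinetic enolisation at the methyl group (LiN(SiMe3)2, 2.2 equiv, −78 °C) and C-acetylation with 1-acetylimidazole returns to the route at 15.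

**Step 3.** Most likely to go wrong: slow methylenation of the hindered ketone, with migration of the allyl double bond into conjugation under the Lewis-acidic conditions (the same migration can begin in step 2).
Fallback: avoid the ketone altogether. Set out from 5 and couple it with ethyl 2-bromo-3-methylbut-2-enoate (Pd(PPh3)4, CuI, DMF) to give ethyl 3-methyl-2-(prop-2-enyl)but-2-enoate F10. Reduction with i-Bu2AlH should give 3-methyl-2-(prop-2-enyl)but-2-en-1-ol F11. Johnson–Claisen rearrangement with triethyl orthoacetate (propionic acid cat., 140 °C) builds the gem-dimethyl quaternary carbon and the 1,1-disubstituted alkene together, giving ethyl 3,3-dimethyl-4-methylidenehept-6-enoate F12. Saponification with LiOH should give 3,3-dimethyl-4-methylidenehept-6-enoic acid F13, and the pivaloyl mixed anhydride of F13 acylates 3 to return to the route at 8.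

**Step 8.** Most likely to go wrong: incomplete methylenation or enolisation at the neopentyl C11 carbonyl, leaving the mono-methylenated ketone.
Fallback: set out from 17 and add Me3SiCH2Li/CeCl3 (THF, −78 °C), a non-basic reagent for hindered, enolisable ketones, to both carbonyls to give (4S)-4-bromo-2-[3-hydroxy-3-methyl-4-(trimethylsilyl)butyl]-3,3-dimethyl-2-(prop-2-enyl)-1-[(trimethylsilyl)methyl]cyclohexan-1-ol F14. Peterson elimination of both β-hydroxysilanes with KH in THF (or aqueous HF in MeCN if the alkoxide is troublesome) returns to the route at 18.

## Further compounds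

F1 | step 7 | 6-[(3S)-3-bromo-4,4-dimethyl-5-methylideneoct-7-enyl]-2,2-dimethyl-1,3-dioxin-4-one | CC1(C)OC(CC[C@H](Br)C(C)(C)C(=C)CC=C)=CC(=O)O1
F2 | step 7 | cyclobutane-fused dioxanone photoadduct (analogue of 16 with the ring oxygen of a 2,2-dimethyl-1,3-dioxan-4-one on the carbinol carbon and its lactone carbonyl on the adjacent cyclobutane carbon) | O3[C@]12CC[C@H](Br)C(C)(C)[C@@]1(CC=C)C[C@@H]2C(=O)OC3(C)C
F3 | step 7 | methyl 3-[(1S,3S)-3-bromo-2,2-dimethyl-6-oxo-1-(prop-2-enyl)cyclohexyl]propanoate | O=C1CC[C@H](Br)C(C)(C)[C@@]1(CC=C)CCC(=O)OC
F4 | step 7 | 3-[(1S,3S)-3-bromo-2,2-dimethyl-6-oxo-1-(prop-2-enyl)cyclohexyl]-N-methoxy-N-methylpropanamide | O=C1CC[C@H](Br)C(C)(C)[C@@]1(CC=C)CCC(=O)N(C)OC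
F5 | step 10 | (2S,4S)-4-bromo-3,3-dimethyl-2-(3-methylbut-3-enyl)-2-(prop-2-enyl)cyclohexan-1-one | O=C1CC[C@H](Br)C(C)(C)[C@@]1(CC=C)CCC(C)=C
F6 | step 10 | (4S,6S)-4-bromo-5,5,9-trimethylspiro[5.5]undec-8-en-1-one | O=C1CC[C@H](Br)C(C)(C)[C@@]12CCC(C)=CC2
F7 | step 10 | (4S,6S,8R,9R)-4,8-dibromo-9-hydroxy-5,5,9-trimethylspiro[5.5]undecan-1-one | O=C1CC[C@H](Br)C(C)(C)[C@@]12CC[C@@](C)(O)[C@H](Br)C2
F8 | step 6 | (5S)-5-bromo-6,6-dimethyl-7-methylidenedec-9-en-2-one N,N-dimethylhydrazone | CC(=NN(C)C)CC[C@H](Br)C(C)(C)C(=C)CC=C
F9 | step 6 | (5S)-5-bromo-6,6-dimethyl-7-methylidenedec-9-en-2-one | CC(=O)CC[C@H](Br)C(C)(C)C(=C)CC=C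
F10 | step 3 | ethyl 3-methyl-2-(prop-2-enyl)but-2-enoate | CCOC(=O)C(CC=C)=C(C)C
F11 | step 3 | 3-methyl-2-(prop-2-enyl)but-2-en-1-ol | OCC(CC=C)=C(C)C
F12 | step 3 | ethyl 3,3-dimethyl-4-methylidenehept-6-enoate | CCOC(=O)CC(C)(C)C(=C)CC=C
F13 | step 3 | 3,3-dimethyl-4-methylidenehept-6-enoic acid | OC(=O)CC(C)(C)C(=C)CC=C
F14 | step 8 | (4S)-4-bromo-2-[3-hydroxy-3-methyl-4-(trimethylsilyl)butyl]-3,3-dimethyl-2-(prop-2-enyl)-1-[(trimethylsilyl)methyl]cyclohexan-1-ol (carbinol centres as formed) | C[Si](C)(C)CC1(O)CC[C@H](Br)C(C)(C)[C@@]1(CC=C)CCC(C)(O)C[Si](C)(C)C
A1 | alternative 1 | tricyclic cyclopropyl ketone (cyclopropane C1/C6/C11, ketone at C2, silyl ether at C8) | O=C1CCC[C@@]23[C@@H]1[C@]2(C)CC[C@@H](O[Si](C)(C)C(C)(C)C)C3(C)C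
A2 | alternative 1 | 5-[(5R)-5-(tert-butyldimethylsilyloxy)-2,6,6-trimethylcyclohex-1-en-1-yl]-1-diazopentan-2-one | [N-]=[N+]=CC(=O)CCCC1=C(C)CC[C@@H](O[Si](C)(C)C(C)(C)C)C1(C)C
A3 | alternative 2 | bromo δ-lactone (2-oxabicyclo[2.2.2]octan-3-one bridging C6 and C3, bromine at C2, open ring A chain) | CC(C)(C)[Si](C)(C)OCC[C@@H](O)C(C)(C)[C@@]12CC[C@@](C)(OC1=O)[C@H](Br)C2
A4 | alternative 2 | 1-[5-(tert-butyldimethylsilyloxy)-3-hydroxy-2-methylpentan-2-yl]-4-methylcyclohex-3-ene-1-carboxylic acid (configuration as in the SMILES) | CC(C)(C)[Si](C)(C)OCC[C@@H](O)C(C)(C)[C@]1(C(=O)O)CCC(C)=CC1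
A5 | alternative 3 | spiro enone with C8 silyl ether and C2/C3 acetonide | O=C1C=C[C@@H](O[Si](C)(C)C(C)(C)C)C(C)(C)[C@@]12CC[C@@]3(C)OC(C)(C)O[C@H]3C2
A6 | alternative 3 | (4R)-4-(tert-butyldimethylsilyloxy)-5,5-dimethylcyclohex-2-en-1-one | O=C1C=C[C@@H](O[Si](C)(C)C(C)(C)C)C(C)(C)C1
A7 | alternative 3 | (4R,5R)-4-(2-iodoethyl)-5-(iodomethyl)-2,2,4-trimethyl-1,3-dioxolane | ICC[C@@]1(C)OC(C)(C)O[C@H]1CI
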